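(All runs are calculated for substances that don't exist, and the scatter is random.)

We want to know which way of running the same charge leaves the most target after 2.5 min, and birch is the hard case, since its partner arrives slowly. Alder is the gamma run left to that time.

all flasks: free catalyst 3 mol%
- gamma: starting material 5 mM; partner 1.2 equiv; run made earlier
- alpha: starting material 3.4 mM; partner 1.2 equiv; run made earlier
- beta: starting material 7.5 mM; partner 1.2 equiv; run made earlier
- theta: starting material 5 mM; partner 1.8 equiv; run made earlier
- alder: starting material 5.0 mM; partner 1.20 equiv; a closed flask charged with all of it at once and left for 2.5 min; time 2.5 min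
- oak: starting material 5.0 mM (fed, over 2.00 min); partner 1.20 equiv; all but starting material at the start; starting material goes in evenly over 2.00 min, the run ends at 2.5 min; time 2.5 min
- maple: starting material 5.0 mM; partner 1.20 equiv; one stirred flow tank at steady state, fed with the mixture as stated, mean residence time 2.5 min
- birch: starting material 5.0 mM; partner 1.20 equiv (fed, over 2.00 min); all but partner at the start; partner goes in evenly over 2.00 min, the run ends at 2.5 min; time 2.5 min

- gamma (time / s: target / %, starting material / %): 15.0: 21.6, 66.6; 30.0: 38.7, 43.7; 50.0: 56.4, 22.0; 60.0: 60.7, 16.7; 80.0: 69.2, 7.2; 90.0: 71.9, 6.9
- alpha (time / s: target / %, starting material / %): 10.0: 10.9, 78.4; 15.0: 17.6, 69.9; 25.0: 28.1, 55.1; 40.0: 38.9, 38.5; 80.0: 57.6, 15.7; 120: 70.3, 8.5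
- beta (time / s: target / %, starting material / %): 10.0: 17.4, 74.0; 15.0: 25.8, 63.3; 25.0: 38.8, 46.2; 40.0: 57.9, 21.3; 80.0: 76.7, 3.1; 120: 83.3, 2.7
- theta (time / s: target / %, starting material / %): 10.0: 15.1, 76.1; 20.0: 27.9, 57.2; 30.0: 38.6, 42.6; 60.0: 62.0, 17.4; 120: 78.9, 2.1

(scatter of a reading: 1 percentage point)

- the stated concentrations are those of everything mixed, before any reaction; amounts are the same in each set-up
- the numbers in the tables scatter with a standard deviation of 1 percentage point
- the feed brings no volume worth counting
- the earlier runs were made in a closed, stirred flask

- the set-up with the highest amount of target at the outlet or at the end, in percent of the starting material put in ("none" if the first two lie within 2 percentage points) (alder / oak / maple / birch / none)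
- amount of target at the outlet or at the end, in percent of the starting material put in, alder
- amount of target at the outlet or at the end, in percent of the starting material put in, oak
- amount of target at the outlet or at the end, in percent of the starting material put in, maple
- amount of target at the outlet or at the end, in percent of the starting material put in, birch

The gamma and theta runs differ in partner, 1.2 equiv against 1.8 equiv, yet at 60.0 s they read alike: target 60.7% against 62.0%, starting material 16.7% against 17.4%. Gamma's partner charge, 120% on the scale of the starting material, still stood above the 60.7% of target made, so between these two charges, with partner in excess, the pace reads as zero order in partner.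

Birch differs in that partner must first arrive. It comes at 0.600 min⁻¹, and this feed pace, the fraction of the starting material charged that the delivered partner matches per unit time, multiplied by the elapsed time gives a ceiling on target during the feed, one partner going into one target. Gamma's opening pace of 0.864 min⁻¹ is faster than the feed. At 30.0 s the ceiling is 30.0% against gamma's 38.7%, so birch is by then at least 8.7 percentage points behind, and at 60.0 s the ceiling of 60.0% has met gamma's reading. The readings also show material that is neither starting material nor target, 22.6% in gamma at 60.0 s, and starting material waiting for partner has time to join it, so we place birch below alder, without a figure of our own.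

The forecast names alder as best, with alder 83%, oak 73%, maple 72% and birch 79% (range 68% to 85%), and says of birch: “This is the least certain, since behaviour under partner starvation is untested.”

The flask gives alder as best, with alder 80.5%, oak 74.2%, maple 71.1% and birch 72.9%, so the forecast for birch stands 6.1 points too high.

    partner + catalyst intermediate A → catalyst intermediate B (k = 1600 M⁻¹ s⁻¹)
    catalyst intermediate B → free catalyst + target (k = 1.10 s⁻¹)
    starting material ⇌ dormant form (K = 1.60, k = 0.00920 s⁻¹)
    starting material + free catalyst → catalyst intermediate A (k = 240 M⁻¹ s⁻¹)

At 1.25 min birch had received 75.0% and held target 52.1%, below the ceiling, with partner at 18.7% of its own charge. The neighbour, birch with 0.300 equiv of partner, has its pace cut to 0.150 min⁻¹, so its ceiling after 2.00 min of feed is 30.0%. Its target ends at 30.0%, on that ceiling, with partner, the limiting reagent, down to 0.0075% of its charge and starting material still at 25.9%.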